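**Retrosynthetic overview**
- Target ⇒ tricyclic tertiary α-ketol (C7 ketone, C8–OH): dehydration inside the nine-membered ring can only give the ring-cis C8=C9 alkene, which is the (E)-enone.
- Ring C (azonane) ⇒ intramolecular N-alkylation of the methylaminopropyl arm on C8 by the 3-chloropropyl arm on C15.
- Ring B (key step) ⇒ C7–C8 bond by carbene-catalysed intramolecular crossed benzoin: the C7 aldehyde reacts as an acyl anion with the C8 ketone carbonyl.
- Keto-aldehyde ⇒ ring A β-diketone: quaternary C15 by C-alkylation anti to the C5 allyl group, C1–OH by hydroxyl-assisted reduction, aldehyde by ozonolysis of the allyl group.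
- Ring A ⇒ 3-methylcyclohex-2-enone: asymmetric β-borylation/oxidation (C3), Saegusa oxidation, conjugate allylation/C-acylation (C5). Ring order: A from the start, then B, then C.

Assumption: 4-[(tert-butoxycarbonyl)(methyl)amino]butanoic acid is taken as a purchasable catalogue compound.

Labels: carbons keep the target locants throughout: C1 (CH–OAc), C2, C3 (C(CH3)OAc), C4, C5 (ring-fusion CH), C6, C7 (C=O), C8=C9, C10, C11, N, C12–C14, C15 (quaternary C). β is the face of the cyclohexane that carries the C3 oxygen, α the face of the C3 methyl group. "Acyl" means the 4-[(tert-butoxycarbonyl)(methyl)amino]butanoyl group (C8–C11 plus N).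

**Route**

Step 1
Reactants: 1 4-[(tert-butoxycarbonyl)(methyl)amino]butanoic acid
Product: 2 tert-butyl N-[4-(benzotriazol-1-yl)-4-oxobutyl]-N-methylcarbamate
Conditions: 1H-benzotriazole, DCC, CH2Cl2, 0 °C → rt
Reagents that add atoms: 1H-benzotriazole, c1ccc2[nH]nnc2c1
Why: Carbodiimide coupling gives a bench-stable neutral N-acylbenzotriazole (Katritzky-type acyl donor) suited to C-acylation of a ketone enolate; no stereocentre is involved.

Step 2
Reactants: 3 3-methylcyclohex-2-en-1-one
Product: 5 (S)-3-hydroxy-3-methylcyclohexan-1-one, via boronate 4 (not isolated)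
Conditions: B2pin2 (1.2 equiv), CuCl (5 mol%), NaOtBu (8 mol%), QuinoxP* (6 mol%, the enantiomer that gives (R)-4), MeOH (2 equiv), THF, rt; then 30% H2O2, pH 7 phosphate buffer, 0 °C
Reagents that add atoms: bis(pinacolato)diboron, CC1(C)OB(OC1(C)C)B1OC(C)(C)C(C)(C)O1 (boryl group of 4 only); hydrogen peroxide, OO
Why: Copper-catalysed enantioselective conjugate borylation of a β-substituted cyclic enone, with facial control by the P-chiral bisphosphine, followed by stereoretentive C–B oxidation sets the tertiary C3 carbinol.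

Step 3
Reactants: 5 (S)-3-hydroxy-3-methylcyclohexan-1-one
Product: 7 (S)-5-methyl-5-(trimethylsilyloxy)cyclohex-2-en-1-one, via bis-silyl enol ether 6 (not isolated)
Conditions: LiN(iPr)2 (2.2 equiv), Me3SiCl (2.5 equiv, in situ quench), THF, −78 °C; then Pd(OAc)2 (1.1 equiv), MeCN, rt
Reagents that add atoms: chlorotrimethylsilane, C[Si](C)(C)Cl
Why: Kinetic deprotonation occurs at the CH2 remote from the quaternary carbinol carbon while the tertiary OH is capped, and Saegusa–Ito oxidation of the silyl enol ether gives the enone without touching C3.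

Step 4
Reactants: 7 (S)-5-methyl-5-(trimethylsilyloxy)cyclohex-2-en-1-one; 2 tert-butyl N-[4-(benzotriazol-1-yl)-4-oxobutyl]-N-methylcarbamate
Product: 10 5β-allyl-15-acyl-3α-methyl-3β-(trimethylsilyloxy)cyclohexan-1-one (β-diketone; largely enolised), via silyl enol ether 8 (not isolated), via lithium enolate 9 (not isolated)
Conditions: allylMgBr/CuBr·SMe2 (1.5 equiv each), LiCl, Me3SiCl (2 equiv), THF, −78 °C; pentane filtration, crude 8 used directly; MeLi (1.05 equiv), THF, 0 °C; then −78 °C, LiN(SiMe3)2 (1.1 equiv), 2 (1.1 equiv); NH4Cl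
Reagents that add atoms: allylmagnesium bromide, C=CC[Mg]Br; chlorotrimethylsilane, C[Si](C)(C)Cl (enol silyl group of 8 only); methyllithium, [Li]C (lithium of 9 only)
Why: Silyl-chloride-assisted conjugate allylation with an allylcopper reagent attacks C5 axially, syn to the pseudo-axial silyloxy group (methyl equatorial), so the allyl group ends cis to the C3 oxygen; the regiodefined lithium enolate released by MeLi is then C-acylated by the N-acylbenzotriazole (Claisen-type acylation).

Step 5
Reactants: 10 5β-allyl-15-acyl-3α-methyl-3β-(trimethylsilyloxy)cyclohexan-1-one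
Product: 12 15β-acyl-5β-allyl-15α-(3-chloropropyl)-3β-hydroxy-3α-methylcyclohexan-1-one, via cesium enolate 11 (not isolated)
Conditions: ICH2CH2CH2Cl (1.5 equiv), CsF (3 equiv), DMF, rt
Reagents that add atoms: 1-chloro-3-iodopropane, ClCCCI; cesium fluoride, [Cs+].[F-] (cesium of 11 only)
Why: Fluoride-mediated C-alkylation of a β-dicarbonyl compound (fluoride also cleaves the silyl ether; only the iodide terminus reacts) brings the electrophile to C15 anti to the adjacent C5 allyl group, which sets the quaternary centre with the acyl group β and the chloropropyl arm α.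

Step 6
Reactants: 12 15β-acyl-5β-allyl-15α-(3-chloropropyl)-3β-hydroxy-3α-methylcyclohexan-1-one
Product: 13 15β-acyl-5β-allyl-15α-(3-chloropropyl)-3α-methylcyclohexane-1β,3β-diol
Conditions: Et2BOMe (1.1 equiv), THF/MeOH (4:1), −78 °C; NaBH4 (1.1 equiv); AcOH, MeOH co-evaporation
Reagents that add atoms: none
Why: Hydroxyl-assisted reduction of a β-hydroxy ketone (Narasaka–Prasad type): boron complexation of C3–OH and C1=O makes the ring ketone the more electrophilic carbonyl, and hydride enters from the α face, anti to the C3 oxygen and the β acyl group, giving the cis-1,3-diol while the neopentyl acyclic C8 ketone is left.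

Step 7
Reactants: 13 15β-acyl-5β-allyl-15α-(3-chloropropyl)-3α-methylcyclohexane-1β,3β-diol
Product: 14 15β-acyl-5β-allyl-15α-(3-chloropropyl)-3α-methylcyclohexane-1β,3β-diyl diacetate
Conditions: Ac2O (6 equiv), DMAP (1 equiv), Et3N, CH2Cl2, rt then 40 °C
Reagents that add atoms: acetic anhydride, CC(=O)OC(C)=O
Why: DMAP-catalysed acylation (Steglich conditions) esterifies the secondary alcohol and, on warming, the tertiary alcohol; no stereocentre is touched and the C1 acetate can no longer undergo retro-aldol cleavage.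

Step 8
Reactants: 14 15β-acyl-5β-allyl-15α-(3-chloropropyl)-3α-methylcyclohexane-1β,3β-diyl diacetate
Product: 16 15β-acyl-15α-(3-chloropropyl)-3α-methyl-5β-(2-oxoethyl)cyclohexane-1β,3β-diyl diacetate, via ozonide 15 (not isolated)
Conditions: O3, CH2Cl2, −78 °C; then PPh3, −78 °C → rt
Reagents that add atoms: ozone, [O-][O+]=O
Why: Ozonolysis with reductive work-up cleaves the only alkene to the C7 aldehyde; carbamate, chloride, esters and ketone are inert.

Step 9
Reactants: 16 15β-acyl-15α-(3-chloropropyl)-3α-methyl-5β-(2-oxoethyl)cyclohexane-1β,3β-diyl diacetate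
Product: 17 cis-fused hydrindanone α-ketol: C7 ketone; C8 tertiary alcohol carrying the 3-[(tert-butoxycarbonyl)(methyl)amino]propyl arm; 15α-(3-chloropropyl); 1β,3β-diacetate
Conditions: 2-mesityl-6,7-dihydro-5H-pyrrolo[2,1-c][1,2,4]triazol-2-ium chloride (20 mol%), iPr2NEt (30 mol%), THF, 40 °C
Reagents that add atoms: none
Why: N-heterocyclic-carbene-catalysed intramolecular crossed aldehyde–ketone benzoin reaction: the Breslow intermediate turns the C7 aldehyde carbon into an acyl anion that adds to the C8 ketone carbon, closing the five-membered ring necessarily cis on the preset C5/C15 centres; the C8 carbinol configuration is uncontrolled and irrelevant because C8 becomes sp2 in step 11.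

Step 10
Reactants: 17 cis-fused hydrindanone α-ketol
Product: 20 tricyclic azonane α-ketol (N-methyl; C8–OH; C7 ketone; 1β,3β-diacetate), via amine trifluoroacetate 18 (not isolated), via iodo amine 19 (not isolated)
Conditions: TFA/CH2Cl2 (1:4), 0 °C; evaporate; NaI (3 equiv), K2CO3 (5 equiv), MeCN (0.002 M), 70 °C
Reagents that add atoms: trifluoroacetic acid, OC(=O)C(F)(F)F (counter-ion of 18 only); sodium iodide, [Na+].[I-] (iodine of 19 only)
Why: Acidolysis of the N-Boc group (much faster than ionisation of the tertiary acetate at 0 °C), Finkelstein exchange and intramolecular SN2 N-alkylation at high dilution close the azonane across the two vicinal arms on C8 and C15, the ring closure used for fawcettimine-type azonanes; no stereocentre changes.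

Step 11
Reactants: 20 tricyclic azonane α-ketol
Product: 21 CNP0386920.1 (target)
Conditions: Ph2S[OC(CF3)2Ph]2 (Martin sulfurane, 2 equiv), CH2Cl2, 0 °C → rt
Reagents that add atoms: none
Why: Martin sulfurane dehydration of the tertiary α-ketol can only remove a C9 hydrogen (C15 is quaternary), and inside the nine-membered ring only the ring-cis alkene forms, which is the (E)-enone with C10 anti to the C7 carbonyl.

**Compound list**

1 | 4-[(tert-butoxycarbonyl)(methyl)amino]butanoic acid | CN(CCCC(=O)O)C(=O)OC(C)(C)C | starting material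
2 | tert-butyl N-[4-(benzotriazol-1-yl)-4-oxobutyl]-N-methylcarbamate | CN(CCCC(=O)n1nnc2ccccc12)C(=O)OC(C)(C)C | intermediate
3 | 3-methylcyclohex-2-en-1-one | CC1=CC(=O)CCC1 | starting material
4 | (R)-3-methyl-3-(4,4,5,5-tetramethyl-1,3,2-dioxaborolan-2-yl)cyclohexan-1-one | O=C1C[C@@](C)(B2OC(C)(C)C(C)(C)O2)CCC1 | intermediate
5 | (S)-3-hydroxy-3-methylcyclohexan-1-one | O=C1C[C@@](C)(O)CCC1 | intermediate
6 | (S)-trimethyl{[5-methyl-5-(trimethylsilyloxy)cyclohex-1-en-1-yl]oxy}silane | C[Si](C)(C)OC1=CCC[C@](C)(O[Si](C)(C)C)C1 | intermediate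
7 | (S)-5-methyl-5-(trimethylsilyloxy)cyclohex-2-en-1-one | O=C1C[C@@](C)(O[Si](C)(C)C)CC=C1 | intermediate
8 | silyl enol ether of 5β-allyl-3α-methyl-3β-(trimethylsilyloxy)cyclohexanone (C1=C15 enol; allyl cis to OSiMe3) | C[Si](C)(C)OC1=C[C@H](CC=C)C[C@](C)(O[Si](C)(C)C)C1 | intermediate
9 | lithium enolate corresponding to 8 | [Li]OC1=C[C@H](CC=C)C[C@](C)(O[Si](C)(C)C)C1 | intermediate
10 | 5β-allyl-15-acyl-3α-methyl-3β-(trimethylsilyloxy)cyclohexan-1-one (keto form drawn with the acyl group α; enolisable) | O=C1C[C@@](C)(O[Si](C)(C)C)C[C@@H](CC=C)[C@@H]1C(=O)CCCN(C)C(=O)OC(C)(C)C | intermediate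
11 | cesium enolate of the desilylated β-diketone (3β-OH free) | [Cs+].[O-]C1=C(C(=O)CCCN(C)C(=O)OC(C)(C)C)[C@H](CC=C)C[C@](C)(O)C1 | intermediate
12 | 15β-acyl-5β-allyl-15α-(3-chloropropyl)-3β-hydroxy-3α-methylcyclohexan-1-one | O=C1C[C@@](C)(O)C[C@@H](CC=C)[C@]1(C(=O)CCCN(C)C(=O)OC(C)(C)C)CCCCl | intermediate
13 | 15β-acyl-5β-allyl-15α-(3-chloropropyl)-3α-methylcyclohexane-1β,3β-diol | O[C@H]1C[C@@](C)(O)C[C@@H](CC=C)[C@]1(C(=O)CCCN(C)C(=O)OC(C)(C)C)CCCCl | intermediate
14 | 1β,3β-diacetate of 13 | CC(=O)O[C@H]1C[C@@](C)(OC(C)=O)C[C@@H](CC=C)[C@]1(C(=O)CCCN(C)C(=O)OC(C)(C)C)CCCCl | intermediate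
15 | 1,2,4-trioxolane (ozonide) of the allyl group of 14 | CC(=O)O[C@H]1C[C@@](C)(OC(C)=O)C[C@@H](CC2OCOO2)[C@]1(C(=O)CCCN(C)C(=O)OC(C)(C)C)CCCCl | intermediate
16 | 5β-(2-oxoethyl) keto-aldehyde diacetate | CC(=O)O[C@H]1C[C@@](C)(OC(C)=O)C[C@@H](CC=O)[C@]1(C(=O)CCCN(C)C(=O)OC(C)(C)C)CCCCl | intermediate
17 | cis-hydrindanone α-ketol (C7 ketone; C8–OH, both C8 epimers) | CC(=O)O[C@H]1C[C@@](C)(OC(C)=O)C[C@H]2CC(=O)C(O)(CCCN(C)C(=O)OC(C)(C)C)[C@]21CCCCl | intermediate
18 | methylammonium trifluoroacetate of N-deprotected 17 | CC(=O)O[C@H]1C[C@@](C)(OC(C)=O)C[C@H]2CC(=O)C(O)(CCC[NH2+]C)[C@]21CCCCl.[O-]C(=O)C(F)(F)F | intermediate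
19 | free secondary amine with the 3-iodopropyl arm | CC(=O)O[C@H]1C[C@@](C)(OC(C)=O)C[C@H]2CC(=O)C(O)(CCCNC)[C@]21CCCI | intermediate
20 | tricyclic azonane α-ketol (C8–OH, both C8 epimers) | CC(=O)O[C@H]1C[C@@](C)(OC(C)=O)C[C@H]2CC(=O)C3(O)CCCN(C)CCC[C@@]321 | intermediate
21 | CNP0386920.1 | CC(=O)O[C@H]1C[C@@](C)(OC(C)=O)C[C@H]2CC(=O)/C3=C/CCN(C)CCC[C@@]321 | target

**Totals**
Total step count: 11. Longest linear sequence: 10 steps (steps 2 to 11, from 3-methylcyclohex-2-en-1-one).

**Three steps most likely to fail**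

Step 9 (carbene-catalysed benzoin). The ketone is flanked by a quaternary carbon, the addition is reversible, and intramolecular aldol of the C9 enolate onto the aldehyde competes. Fallback, from 16 back to 17: the same C7–C8 bond is made by reductive ketyl coupling. SmI2 (2.2 equiv, THF/t-BuOH, −78 °C) cyclises the aldehyde onto the ketone to the cis-fused 7,8-diol F8. Oxidation of its secondary hydroxyl (Dess–Martin periodinane, NaHCO3, CH2Cl2) then gives 17.

Step 5 (quaternary centre by C-alkylation). O-alkylation or low conversion with an unactivated primary iodide next to the substituted C5 is possible. Fallback, from 10 back to 12: conjugate addition replaces alkylation. Michael addition of 10 to acrolein (Et3N cat., CH2Cl2, 0 °C), again anti to the allyl group, gives the 15α-(3-oxopropyl) silyl ether F5. NaBH4 in MeOH at −78 °C reduces only the aldehyde to the 15α-(3-hydroxypropyl) silyl ether F6. Appel chlorination (PPh3, CCl4) gives the 15α-(3-chloropropyl) silyl ether F7, and AcOH/THF/H2O removes the silyl group to give 12.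

Step 4 (one-pot conjugate allylation/C-acylation). Risks are 1,2-addition of the allyl reagent, modest facial selectivity at C5, and sluggish acylation of the hindered enolate. Fallback, from 5 back to 10: the two bonds are made in the opposite order. Silylation of 5 (Me3SiCl, imidazole) gives (S)-3-methyl-3-(trimethylsilyloxy)cyclohexan-1-one F1. Its kinetic enolate (LiN(iPr)2, 2.2 equiv, −78 °C) is acylated with 2 to the 2-acyl ketone F2. Selenenylation (PhSeCl, pyridine) gives the 2-acyl-2-(phenylselanyl) ketone F3. Oxidation with H2O2 and syn-elimination gives the 2-acylcyclohex-2-enone F4. This doubly activated acceptor takes the allyl group from allylMgBr/CuBr·SMe2 at −78 °C, cis to the silyloxy group, to give 10.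

**Further compounds**

F1 | step 4 | (S)-3-methyl-3-(trimethylsilyloxy)cyclohexan-1-one | O=C1C[C@@](C)(O[Si](C)(C)C)CCC1
F2 | step 4 | 15-acyl-3α-methyl-3β-(trimethylsilyloxy)cyclohexan-1-one (enolisable at C15) | O=C1C[C@@](C)(O[Si](C)(C)C)CCC1C(=O)CCCN(C)C(=O)OC(C)(C)C
F3 | step 4 | 15-acyl-15-(phenylselanyl)-3α-methyl-3β-(trimethylsilyloxy)cyclohexan-1-one (C15 epimers) | O=C1C[C@@](C)(O[Si](C)(C)C)CCC1([Se]c2ccccc2)C(=O)CCCN(C)C(=O)OC(C)(C)C
F4 | step 4 | 2-acyl-(S)-5-methyl-5-(trimethylsilyloxy)cyclohex-2-en-1-one | O=C1C[C@@](C)(O[Si](C)(C)C)CC=C1C(=O)CCCN(C)C(=O)OC(C)(C)C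
F5 | step 5 | 15β-acyl-5β-allyl-3α-methyl-15α-(3-oxopropyl)-3β-(trimethylsilyloxy)cyclohexan-1-one | O=C1C[C@@](C)(O[Si](C)(C)C)C[C@@H](CC=C)[C@]1(C(=O)CCCN(C)C(=O)OC(C)(C)C)CCC=O
F6 | step 5 | 15β-acyl-5β-allyl-15α-(3-hydroxypropyl)-3α-methyl-3β-(trimethylsilyloxy)cyclohexan-1-one | O=C1C[C@@](C)(O[Si](C)(C)C)C[C@@H](CC=C)[C@]1(C(=O)CCCN(C)C(=O)OC(C)(C)C)CCCO
F7 | step 5 | 15β-acyl-5β-allyl-15α-(3-chloropropyl)-3α-methyl-3β-(trimethylsilyloxy)cyclohexan-1-one | O=C1C[C@@](C)(O[Si](C)(C)C)C[C@@H](CC=C)[C@]1(C(=O)CCCN(C)C(=O)OC(C)(C)C)CCCCl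
F8 | step 9 | cis-fused hydrindane-7,8-diol (C7 secondary OH, C8 tertiary OH; diastereomers) | CC(=O)O[C@H]1C[C@@](C)(OC(C)=O)C[C@H]2CC(O)C(O)(CCCN(C)C(=O)OC(C)(C)C)[C@]21CCCCl
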